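The butenolide is disconnected at its O1–C5 bond: C3, C4 and the unsubstituted C5 methylene of the 2(5H)-furanone ring are the three allene carbons of an achiral tert-butyl 2-alkylbuta-2,3-dienoate, and the ring oxygen is its ester carbonyl oxygen. An AuCl3-catalysed 5-endo cyclisation with loss of isobutene closes the lactone in one operation on the fully assembled chain. The chain comes from a C2-symmetric (2R,6R)-diallyl diol made by a double Evans allylation of a pimeloyl bis-imide; its two homotopic arms become iodides and are differentiated by mono-phosphonium formation, a Z-selective Wittig reaction and alkylation of a but-2-ynoate cumulenolate.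

Key step: step 10

Remark: tert-butyl but-2-ynoate and 1-{[tert-butyl(dimethyl)silyl]oxy}propan-2-one are taken as catalogue compounds. The 1,1-disubstituted allene of the key-step precursor has no stereogenic axis, so no allene chirality has to be controlled. Steps 1 and 2 are two-directional, so each consumes two molecules of its partner (2 and 5 respectively); the second molecule is entered on the line for reagents that add atoms.

Step 1
Reactants: 1 heptanedioyl dichloride (pimeloyl chloride); 2 (4S)-4-benzyl-1,3-oxazolidin-2-one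
Product: 4 1,7-bis[(4S)-4-benzyl-2-oxo-1,3-oxazolidin-3-yl]heptane-1,7-dione, via lithium oxazolidinide 3 (not isolated)
Conditions: 2 (2.1 equiv), n-BuLi (2.1 equiv), THF, −78 °C; then 1 (1.0 equiv), −78 °C to 0 °C
Reagents that add atoms: (4S)-4-benzyl-1,3-oxazolidin-2-one (second molecule of 2), O=C1N[C@@H](Cc2ccccc2)CO1
Why: N-acylation of the lithiated oxazolidinone by the diacid chloride is fast at low temperature, and two molecules of 3 place the same (S)-auxiliary on both ends of the C7 diacid (Evans auxiliary acylation).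

Step 2
Reactants: 4 1,7-bis[(4S)-4-benzyl-2-oxo-1,3-oxazolidin-3-yl]heptane-1,7-dione; 5 3-iodoprop-1-ene (allyl iodide)
Product: 7 (2R,6R)-1,7-bis[(4S)-4-benzyl-2-oxo-1,3-oxazolidin-3-yl]-2,6-di(prop-2-en-1-yl)heptane-1,7-dione, via disodium bis-enolate 6 (not isolated)
Conditions: 4 added slowly to NaN(SiMe3)2 (2.3 equiv), THF, −78 °C; then 5 (6 equiv), −78 °C to −45 °C
Reagents that add atoms: 3-iodoprop-1-ene (second molecule of 5), C=CCI
Why: Two-directional Evans asymmetric alkylation, in which inverse addition to excess base takes 4 straight to the bis-enolate (so that a mono-enolate cannot close onto the second imide) and each chelated Z-sodium enolate takes up one allyl iodide on the face opposite the C4 benzyl group, so that the same matched auxiliary control sets R at C2 and at C6 and the minor diastereomers can be removed by chromatography.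

Step 3
Reactants: 7 (2R,6R)-1,7-bis[(4S)-4-benzyl-2-oxo-1,3-oxazolidin-3-yl]-2,6-di(prop-2-en-1-yl)heptane-1,7-dione
Product: 8 (2R,6R)-2,6-di(prop-2-en-1-yl)heptane-1,7-diol
Conditions: LiBH4 (3 equiv), MeOH (3 equiv), THF/Et2O, 0 °C
Reagents that add atoms: none
Why: LiBH4 reductive cleavage of the N-acyloxazolidinones at the exocyclic carbonyl should give the two primary alcohols without touching the α-stereocentres or the terminal alkenes, and the auxiliary is recovered.

Step 4
Reactants: 8 (2R,6R)-2,6-di(prop-2-en-1-yl)heptane-1,7-diol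
Product: 9 (2R,6R)-2,6-di(prop-2-en-1-yl)heptane-1,7-diyl diacetate
Conditions: Ac2O, pyridine, DMAP (cat.), CH2Cl2, 0 °C to rt
Reagents that add atoms: acetic anhydride, CC(=O)OC(C)=O
Why: DMAP-catalysed acetylation installs the two acetates of the target at the outset, so that no later exchange of protecting groups is needed.

Step 5
Reactants: 9 (2R,6R)-2,6-di(prop-2-en-1-yl)heptane-1,7-diyl diacetate
Product: 11 (2R,6R)-2,6-bis(3-hydroxypropyl)heptane-1,7-diyl diacetate, via bis-alkylborane 10 (not isolated)
Conditions: 9-BBN (2.4 equiv), THF, 0 °C to rt; then aq. NaOAc, 30 % H2O2, 0 °C to rt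
Reagents that add atoms: hydrogen peroxide, OO
Why: Brown hydroboration with 9-BBN places boron on the terminal carbon of each allyl group, and the acetate-buffered peroxide oxidation should leave the acetates intact.

Step 6
Reactants: 11 (2R,6R)-2,6-bis(3-hydroxypropyl)heptane-1,7-diyl diacetate
Product: 12 (2R,6R)-2,6-bis(3-iodopropyl)heptane-1,7-diyl diacetate
Conditions: I2, PPh3, imidazole, CH2Cl2, 0 °C to rt
Reagents that add atoms: iodine, II
Why: Appel-type iodination converts both primary alcohols into iodides by SN2 displacement of the alkoxyphosphonium intermediates under neutral conditions.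

Step 7
Reactants: 12 (2R,6R)-2,6-bis(3-iodopropyl)heptane-1,7-diyl diacetate
Product: 13 [(4R,8R)-4,8-bis(acetoxymethyl)-11-iodoundecyl](triphenyl)phosphonium iodide
Conditions: PPh3 (1.0 equiv), 12 (3.0 equiv), MeCN, 80 °C; unreacted 12 recovered by trituration and recycled
Reagents that add atoms: triphenylphosphine, c1ccc(cc1)P(c1ccccc1)c1ccccc1
Why: SN2 quaternisation of triphenylphosphine by a primary iodide, in which the two iodopropyl arms of the C2-symmetric diiodide are homotopic, so that mono-substitution gives a single compound and the excess of 12 suppresses the bis-salt.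

Step 8
Reactants: 13 [(4R,8R)-4,8-bis(acetoxymethyl)-11-iodoundecyl](triphenyl)phosphonium iodide; 14 1-{[tert-butyl(dimethyl)silyl]oxy}propan-2-one
Product: 16 (2R,6R)-2-[(3Z)-5-{[tert-butyl(dimethyl)silyl]oxy}-4-methylpent-3-en-1-yl]-6-(3-iodopropyl)heptane-1,7-diyl diacetate, via phosphorus ylide 15 (not isolated)
Conditions: NaN(SiMe3)2 (1.0 equiv), THF, −78 °C; then 14 (1.5 equiv), −78 °C to 0 °C
Reagents that add atoms: none
Why: Wittig olefination of an α-silyloxy ketone by an unstabilised ylide, a combination known to be strongly Z-selective because the kinetically formed oxaphosphetane places the ylide substituent cis to the CH2OSi group, while at −78 °C neither the primary iodide nor the acetates should compete with the activated ketone.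

Step 9
Reactants: 16 (2R,6R)-2-[(3Z)-5-{[tert-butyl(dimethyl)silyl]oxy}-4-methylpent-3-en-1-yl]-6-(3-iodopropyl)heptane-1,7-diyl diacetate; 17 tert-butyl but-2-ynoate
Product: 19 tert-butyl 2-[(4R,8R,11Z)-4,8-bis(acetoxymethyl)-13-{[tert-butyl(dimethyl)silyl]oxy}-12-methyltridec-11-en-1-yl]buta-2,3-dienoate, via lithium cumulenolate 18 (not isolated)
Conditions: 17 (1.6 equiv), LiN(iPr)2 (commercial solution, 1.5 equiv), THF, −78 °C; then 16, DMPU, −78 °C to −40 °C
Reagents that add atoms: none
Why: γ-Deprotonation of the alkynoate gives a cumulenolate that is alkylated at its α-carbon by the primary iodide (deconjugative α-alkylation of a 2-alkynoate), which forms the C–C bond to the future butenolide C3 and the terminal allene in one step, and the slight excess of 17 over the amide base leaves no free base to attack the acetates.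

Step 10
Reactants: 19 tert-butyl 2-[(4R,8R,11Z)-4,8-bis(acetoxymethyl)-13-{[tert-butyl(dimethyl)silyl]oxy}-12-methyltridec-11-en-1-yl]buta-2,3-dienoate
Product: 20 (2R,6R)-2-[(3Z)-5-{[tert-butyl(dimethyl)silyl]oxy}-4-methylpent-3-en-1-yl]-6-[3-(2-oxo-2,5-dihydrofuran-3-yl)propyl]heptane-1,7-diyl diacetate
Conditions: AuCl3 (5 mol %), CH2Cl2, rt
Reagents that add atoms: none
Why: AuCl3 (trivalent gold) coordinates the terminal C=C of the allenoate and the ester carbonyl oxygen attacks the unsubstituted terminal carbon, which forms the O1–C5 bond of the lactone and turns the former carbonyl oxygen into the ring oxygen. The resulting 2-tert-butoxyfuranylium vinylgold species loses its tert-butyl group as isobutene and protodeauration delivers the C4–H of the butenolide, so the catalyst turns over without added acid or base. The closest known reaction type is the AuCl3-catalysed cyclisation of tert-butyl allenoates to 2(5H)-furanones, a dealkylative relative of the AgNO3-catalysed cycloisomerisation of 2,3-allenoic acids. The single ring is closed in the 5-endo-trig mode. No stereocentre is created, since the allene is achiral (C5 is an unsubstituted methylene) and the two remote stereocentres and the Z-alkene are spectators. The step needs O-attack at the allene terminus and chemoselectivity over the trisubstituted alkene, the allylic silyl ether and the acetates: the first is secured because only the terminal carbon lies within reach of the carbonyl oxygen in a five-membered transition state, the second by the preference of the soft gold centre for the allene under neutral conditions at rt.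

Step 11
Reactants: 20 (2R,6R)-2-[(3Z)-5-{[tert-butyl(dimethyl)silyl]oxy}-4-methylpent-3-en-1-yl]-6-[3-(2-oxo-2,5-dihydrofuran-3-yl)propyl]heptane-1,7-diyl diacetate
Product: 21 (2R,6R)-2-[(3Z)-5-hydroxy-4-methylpent-3-en-1-yl]-6-[3-(2-oxo-2,5-dihydrofuran-3-yl)propyl]heptane-1,7-diyl diacetate
Conditions: HF·pyridine, pyridine, THF, 0 °C to rt
Reagents that add atoms: none
Why: Fluoride-mediated cleavage of the primary allylic silyl ether with buffered HF·pyridine should leave the acetates, the butenolide and the Z-alkene untouched.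

Compound list

1 | heptanedioyl dichloride (pimeloyl chloride) | O=C(Cl)CCCCCC(=O)Cl | starting material
2 | (4S)-4-benzyl-1,3-oxazolidin-2-one | O=C1N[C@@H](Cc2ccccc2)CO1 | starting material
3 | lithium (4S)-4-benzyl-2-oxo-1,3-oxazolidin-3-ide (formed in situ) | [Li]N1[C@@H](Cc2ccccc2)COC1=O | intermediate
4 | 1,7-bis[(4S)-4-benzyl-2-oxo-1,3-oxazolidin-3-yl]heptane-1,7-dione | O=C(CCCCCC(=O)N1[C@@H](Cc2ccccc2)COC1=O)N1[C@@H](Cc2ccccc2)COC1=O | intermediate
5 | 3-iodoprop-1-ene (allyl iodide) | C=CCI | starting material
6 | disodium (1Z,6Z)-1,7-bis[(4S)-4-benzyl-2-oxo-1,3-oxazolidin-3-yl]hepta-1,6-diene-1,7-bis(olate) (formed in situ) | [Na]O/C(=C\CCC/C=C(\O[Na])N1[C@@H](Cc2ccccc2)COC1=O)N1[C@@H](Cc2ccccc2)COC1=O | intermediate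
7 | (2R,6R)-1,7-bis[(4S)-4-benzyl-2-oxo-1,3-oxazolidin-3-yl]-2,6-di(prop-2-en-1-yl)heptane-1,7-dione | O=C([C@@H](CC=C)CCC[C@H](CC=C)C(=O)N1[C@@H](Cc2ccccc2)COC1=O)N1[C@@H](Cc2ccccc2)COC1=O | intermediate
8 | (2R,6R)-2,6-di(prop-2-en-1-yl)heptane-1,7-diol | OC[C@@H](CC=C)CCC[C@H](CC=C)CO | intermediate
9 | (2R,6R)-2,6-di(prop-2-en-1-yl)heptane-1,7-diyl diacetate | CC(=O)OC[C@@H](CC=C)CCC[C@H](CC=C)COC(C)=O | intermediate
10 | (2S,6S)-2,6-bis[3-(9-borabicyclo[3.3.1]nonan-9-yl)propyl]heptane-1,7-diyl diacetate (formed in situ; spatial arrangement as in 9, the descriptor changes only because boron ranks below carbon) | CC(=O)OC[C@@H](CCCB1C2CCCC1CCC2)CCC[C@H](CCCB1C2CCCC1CCC2)COC(C)=O | intermediate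
11 | (2R,6R)-2,6-bis(3-hydroxypropyl)heptane-1,7-diyl diacetate | CC(=O)OC[C@@H](CCCO)CCC[C@H](CCCO)COC(C)=O | intermediate
12 | (2R,6R)-2,6-bis(3-iodopropyl)heptane-1,7-diyl diacetate | CC(=O)OC[C@@H](CCCI)CCC[C@H](CCCI)COC(C)=O | intermediate
13 | [(4R,8R)-4,8-bis(acetoxymethyl)-11-iodoundecyl](triphenyl)phosphonium iodide | CC(=O)OC[C@@H](CCCI)CCC[C@H](CCC[P+](c1ccccc1)(c1ccccc1)c1ccccc1)COC(C)=O.[I-] | intermediate
14 | 1-{[tert-butyl(dimethyl)silyl]oxy}propan-2-one | CC(=O)CO[Si](C)(C)C(C)(C)C | starting material
15 | (2R,6R)-2-(3-iodopropyl)-6-[3-(triphenyl-λ5-phosphanylidene)propyl]heptane-1,7-diyl diacetate (formed in situ) | CC(=O)OC[C@@H](CCCI)CCC[C@H](CCC=P(c1ccccc1)(c1ccccc1)c1ccccc1)COC(C)=O | intermediate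
16 | (2R,6R)-2-[(3Z)-5-{[tert-butyl(dimethyl)silyl]oxy}-4-methylpent-3-en-1-yl]-6-(3-iodopropyl)heptane-1,7-diyl diacetate | CC(=O)OC[C@@H](CCCI)CCC[C@H](CC/C=C(/C)CO[Si](C)(C)C(C)(C)C)COC(C)=O | intermediate
17 | tert-butyl but-2-ynoate | CC#CC(=O)OC(C)(C)C | starting material
18 | lithium 1-tert-butoxybuta-1,2,3-trien-1-olate (formed in situ) | C=C=C=C(O[Li])OC(C)(C)C | intermediate
19 | tert-butyl 2-[(4R,8R,11Z)-4,8-bis(acetoxymethyl)-13-{[tert-butyl(dimethyl)silyl]oxy}-12-methyltridec-11-en-1-yl]buta-2,3-dienoate | CC(=O)OC[C@@H](CCCC(=C=C)C(=O)OC(C)(C)C)CCC[C@H](CC/C=C(/C)CO[Si](C)(C)C(C)(C)C)COC(C)=O | intermediate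
20 | (2R,6R)-2-[(3Z)-5-{[tert-butyl(dimethyl)silyl]oxy}-4-methylpent-3-en-1-yl]-6-[3-(2-oxo-2,5-dihydrofuran-3-yl)propyl]heptane-1,7-diyl diacetate | CC(=O)OC[C@@H](CCCC1=CCOC1=O)CCC[C@H](CC/C=C(/C)CO[Si](C)(C)C(C)(C)C)COC(C)=O | intermediate
21 | (2R,6R)-2-[(3Z)-5-hydroxy-4-methylpent-3-en-1-yl]-6-[3-(2-oxo-2,5-dihydrofuran-3-yl)propyl]heptane-1,7-diyl diacetate | CC(=O)OC[C@@H](CCCC1=CCOC1=O)CCC[C@H](CC/C=C(/C)CO)COC(C)=O | target

Total step count: 11. Longest linear sequence: 11 steps (1 to 21; every other partner is purchased).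

Steps most likely to fail

1. Step 9. What may go wrong: acyl transfer from the acetates to the lithium cumulenolate, alkylation at the γ- instead of the α-carbon, and slow displacement at the unactivated primary iodide. Fallback: setting out from 16, the iodide is heated with tert-butyl (triphenyl-λ5-phosphanylidene)acetate (2.2 equiv, MeCN, reflux). C-alkylation followed by transylidation by the second equivalent should give the α-alkylated stabilised ylide tert-butyl (6R,10R,13Z)-6,10-bis(acetoxymethyl)-15-{[tert-butyl(dimethyl)silyl]oxy}-14-methyl-2-(triphenyl-λ5-phosphanylidene)pentadec-13-enoate F1. Treatment with acetyl chloride and Et3N (CH2Cl2, 0 °C to rt) generates ketene, whose Wittig reaction with the ylide comes back to the route at allenoate 19. No strong base meets the acetates in this sequence.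

2. Step 10. What may go wrong: slow ring closure at the unsubstituted allene terminus, isomerisation of the allene to a 1,3-diene, and ionisation or cleavage of the allylic silyl ether by the Lewis-acidic AuCl3. Fallback: setting out from 19, the tert-butyl ester is removed without protic acid (TMSOTf, 2,6-lutidine, CH2Cl2, 0 °C; aqueous work-up) to give the free allenoic acid 2-[(4R,8R,11Z)-4,8-bis(acetoxymethyl)-13-{[tert-butyl(dimethyl)silyl]oxy}-12-methyltridec-11-en-1-yl]buta-2,3-dienoic acid F2. AgNO3 (10 mol %) in acetone at rt should then cycloisomerise the acid in the same 5-endo sense, with the carboxyl oxygen closing onto the allene CH2, and the sequence comes back to the route at 20.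

3. Step 8. What may go wrong: erosion of the Z-selectivity, enolisation of the ketone, and alkylation of the ylide by the pendant primary iodide. Fallback: setting out from diiodide 12 (used in excess and recycled as in step 7), one iodide is oxidised with trimethylamine N-oxide in DMSO at rt (Ganem oxidation) to the iodo aldehyde (2R,6R)-2-(3-iodopropyl)-6-(3-oxopropyl)heptane-1,7-diyl diacetate F3. Stork–Zhao-type olefination with the α-iodo ylide from ethyltriphenylphosphonium iodide (n-BuLi, I2, then NaN(SiMe3)2, THF, −78 °C) should give the Z-vinyl iodide (2R,6R)-2-[(3Z)-4-iodopent-3-en-1-yl]-6-(3-iodopropyl)heptane-1,7-diyl diacetate F4. Stille coupling with (tributylstannyl)methanol (Pd(PPh3)4, dioxane, 80 °C) replaces the vinylic iodine by CH2OH with retention, the alkyl iodide being much slower in oxidative addition, to give the allylic alcohol (2R,6R)-2-[(3Z)-5-hydroxy-4-methylpent-3-en-1-yl]-6-(3-iodopropyl)heptane-1,7-diyl diacetate F5. Silylation (TBSCl, imidazole, CH2Cl2) comes back to the route at 16.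

Further compounds

F1 | step 9 | tert-butyl (6R,10R,13Z)-6,10-bis(acetoxymethyl)-15-{[tert-butyl(dimethyl)silyl]oxy}-14-methyl-2-(triphenyl-λ5-phosphanylidene)pentadec-13-enoate | CC(=O)OC[C@@H](CCCC(C(=O)OC(C)(C)C)=P(c1ccccc1)(c1ccccc1)c1ccccc1)CCC[C@H](CC/C=C(/C)CO[Si](C)(C)C(C)(C)C)COC(C)=O
F2 | step 10 | 2-[(4R,8R,11Z)-4,8-bis(acetoxymethyl)-13-{[tert-butyl(dimethyl)silyl]oxy}-12-methyltridec-11-en-1-yl]buta-2,3-dienoic acid | CC(=O)OC[C@@H](CCCC(=C=C)C(=O)O)CCC[C@H](CC/C=C(/C)CO[Si](C)(C)C(C)(C)C)COC(C)=O
F3 | step 8 | (2R,6R)-2-(3-iodopropyl)-6-(3-oxopropyl)heptane-1,7-diyl diacetate | CC(=O)OC[C@@H](CCCI)CCC[C@H](CCC=O)COC(C)=O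
F4 | step 8 | (2R,6R)-2-[(3Z)-4-iodopent-3-en-1-yl]-6-(3-iodopropyl)heptane-1,7-diyl diacetate | CC(=O)OC[C@@H](CCCI)CCC[C@H](CC/C=C(/C)I)COC(C)=O
F5 | step 8 | (2R,6R)-2-[(3Z)-5-hydroxy-4-methylpent-3-en-1-yl]-6-(3-iodopropyl)heptane-1,7-diyl diacetate | CC(=O)OC[C@@H](CCCI)CCC[C@H](CC/C=C(/C)CO)COC(C)=O
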